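**Retrosynthetic overview**
- Theasinensin C ⇒ two molecules of (−)-epigallocatechin, joined last by a biomimetic oxidative C2'–C2' coupling of the ring B pyrogallols (quinone addition, then reduction); the flavan stereocentres control the axis.
- (−)-Epigallocatechin ⇒ its hexabenzyl ether ⇒ an achiral 3-benzyloxyflavylium ion; C2 and C3 are set together by a chiral Brønsted acid/Hantzsch ester double transfer hydrogenation (metal-free).
- Flavylium ion ⇒ neutral pseudo-base ⇒ hexa-O-benzylmyricetin ⇒ myricetin (achiral, commercial).
- Ring order: rings A, B and C arrive preformed in myricetin; ring C is carried from pyranone through pyrylium to the saturated pyran; the biaryl bond is made last.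

Assumption: theasinensin C is taken as the (R)-biaryl atropisomer of the 2'-2' linked dimer of (2R,3R)-epigallocatechin (the SMILES fixes only the four carbon stereocentres), and the (R)-configured acid catalyst of step 3 is taken to give the (2R,3R) series (if a test run shows the opposite sense, the (S)-catalyst is used).

**Route**

Step 1
Reactants: 1 myricetin
Product: 2 3,5,7-tris(benzyloxy)-2-[3,4,5-tris(benzyloxy)phenyl]-4H-chromen-4-one (hexa-O-benzylmyricetin)
Conditions: BnBr (8 equiv), K2CO3 (10 equiv), n-Bu4NI (cat.), degassed DMF, Ar, 25 → 65 °C, 24 h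
Reagents that add atoms: benzyl bromide, BrCc1ccccc1
Why: Exhaustive Williamson etherification; excess reagent and heat also alkylate the hydrogen-bonded 5-OH, and argon protects the pyrogallol from air oxidation.

Step 2
Reactants: 2 hexa-O-benzylmyricetin
Product: 3 (±)-3,5,7-tris(benzyloxy)-2-[3,4,5-tris(benzyloxy)phenyl]-4H-chromen-4-ol (flav-2-en-4-ol pseudo-base)
Conditions: LiAlH4 (1.0 equiv), THF, −40 → 0 °C, 1 h; Na2SO4·10H2O quench, filter, concentrate below 25 °C, use crude at once
Reagents that add atoms: none
Why: 1,2-Hydride addition to the vinylogous-ester carbonyl of a 3-alkoxyflavone (the classical first stage of the flavonol-to-anthocyanidin conversion); the non-acidic work-up keeps the acid-labile pseudo-base neutral, and its racemic carbinol centre is erased in step 3.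

Step 3
Reactants: 3 flav-2-en-4-ol pseudo-base
Product: 7 (2R,3R)-3,5,7-tris(benzyloxy)-2-[3,4,5-tris(benzyloxy)phenyl]chromane (hexa-O-benzyl-(−)-epigallocatechin), via flavylium ion pair 4 (not isolated), via enol ether 5 (not isolated), via oxocarbenium ion pair 6 (not isolated)
Conditions: (R)-3,3'-bis(2,4,6-triisopropylphenyl)-BINOL N-triflylphosphoramide (5 mol%), Hantzsch ester (diethyl 2,6-dimethyl-1,4-dihydropyridine-3,5-dicarboxylate, 2.4 equiv), 5 Å MS, toluene/CH2Cl2 4:1, −30 → 0 °C, 24 h
Reagents that add atoms: none
Why: Proposed new method: an anthocyanidin-reductase-like double transfer hydrogenation in which the chiral acid (a) ionises pseudo-base 3 to flavylium ion pair 4, (b) after soft hydride addition from the Hantzsch ester to the unhindered C4 (no stereocentre) protonates the achiral tetrasubstituted enol ether 5 at C2 from one enantioface, as chiral N-triflylphosphoramides are known to do with silyl enol ethers of 2-aryl cyclic ketones and with the regiochemistry by which aqueous acid turns 3-alkoxyflav-2-enes into flavan-3-ones, and (c) holds the resulting O-benzyl oxocarbenium 6 as a contact ion pair that takes the second hydride at C3 on the face anti to the ring B aryl group (the face preference LiBH(s-Bu)3 shows with flavan-3-ones), so proton and hydride add syn and the 2,3-cis (2R,3R) product results; the closest known reaction type is the chiral phosphoric acid/Hantzsch ester cascade reduction of 2,3-disubstituted quinolines (1,4-hydride addition, enantioselective protonation, 1,2-hydride addition), which has not been carried over to benzopyrylium ions or 3-oxygenated flavenes.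

Step 4
Reactants: 7 hexa-O-benzyl-(−)-epigallocatechin
Product: 8 (−)-epigallocatechin, (2R,3R)-2-(3,4,5-trihydroxyphenyl)chromane-3,5,7-triol
Conditions: H2 (1 atm), 20% Pd(OH)2/C, THF/MeOH 1:1, rt, 8 h; filter under Ar
Reagents that add atoms: none
Why: Hydrogenolysis of the five aryl benzyl ethers and the secondary alkyl benzyl ether; the flavan C2–O1 bond and both stereocentres survive these neutral conditions, as is standard in catechin debenzylations.

Step 5
Reactants: 8 (−)-epigallocatechin (two molecules)
Product: 11 theasinensin C, via epigallocatechin ortho-quinone 9 (not isolated), via dehydro dimer quinone 10 (not isolated)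
Conditions: CuCl2 (2.0 equiv), H2O, 25 °C, 4 h; then L-ascorbic acid (5 equiv), 85 °C, 15 min; Sephadex LH-20
Reagents that add atoms: none
Why: Biomimetic oxidative phenol coupling: divalent copper oxidises the ring B pyrogallol to hydroxy-ortho-quinone 9, a second pyrogallol adds 1,4 through its ring CH to forge the C2'–C2' bond, and further oxidation gives the dehydro dimer quinone 10 (dehydrotheasinensin C), whose framework is dictated by the (2R,3R) flavan units so that ascorbate reduction releases mainly the (R)-atropisomer (the one-pot protocol is established for the 3-O-gallate series); the acidic medium and short heating avoid C2 epimerisation.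

**Compound list**
1 | myricetin, 3,5,7-trihydroxy-2-(3,4,5-trihydroxyphenyl)-4H-chromen-4-one (achiral) | O=c1c(O)c(-c2cc(O)c(O)c(O)c2)oc2cc(O)cc(O)c12 | starting material
2 | 3,5,7-tris(benzyloxy)-2-[3,4,5-tris(benzyloxy)phenyl]-4H-chromen-4-one | O=c1c(OCc2ccccc2)c(-c2cc(OCc3ccccc3)c(OCc3ccccc3)c(OCc3ccccc3)c2)oc2cc(OCc3ccccc3)cc(OCc3ccccc3)c12 | intermediate
3 | (±)-3,5,7-tris(benzyloxy)-2-[3,4,5-tris(benzyloxy)phenyl]-4H-chromen-4-ol | OC1C(OCc2ccccc2)=C(c2cc(OCc3ccccc3)c(OCc3ccccc3)c(OCc3ccccc3)c2)Oc2cc(OCc3ccccc3)cc(OCc3ccccc3)c21 | intermediate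
4 | 3,5,7-tris(benzyloxy)-2-[3,4,5-tris(benzyloxy)phenyl]chromenylium (flavylium) cation, paired in step 3 with the catalyst anion | [o+]1c(-c2cc(OCc3ccccc3)c(OCc3ccccc3)c(OCc3ccccc3)c2)c(OCc2ccccc2)cc2c(OCc3ccccc3)cc(OCc3ccccc3)cc12 | intermediate (not isolated)
5 | 3,5,7-tris(benzyloxy)-2-[3,4,5-tris(benzyloxy)phenyl]-4H-chromene (achiral enol ether) | C1C(OCc2ccccc2)=C(c2cc(OCc3ccccc3)c(OCc3ccccc3)c(OCc3ccccc3)c2)Oc2cc(OCc3ccccc3)cc(OCc3ccccc3)c21 | intermediate (not isolated)
6 | benzyl{(2R)-5,7-bis(benzyloxy)-2-[3,4,5-tris(benzyloxy)phenyl]chroman-3-ylidene}oxonium, paired with the catalyst anion | C1C(=[O+]Cc2ccccc2)[C@@H](c2cc(OCc3ccccc3)c(OCc3ccccc3)c(OCc3ccccc3)c2)Oc2cc(OCc3ccccc3)cc(OCc3ccccc3)c21 | intermediate (not isolated)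
7 | (2R,3R)-3,5,7-tris(benzyloxy)-2-[3,4,5-tris(benzyloxy)phenyl]chromane | c1ccccc1COc1cc(OCc2ccccc2)c2c(c1)O[C@H](c1cc(OCc3ccccc3)c(OCc3ccccc3)c(OCc3ccccc3)c1)[C@H](OCc1ccccc1)C2 | intermediate
8 | (−)-epigallocatechin, (2R,3R)-2-(3,4,5-trihydroxyphenyl)chromane-3,5,7-triol | Oc1cc(O)c2c(c1)O[C@H](c1cc(O)c(O)c(O)c1)[C@H](O)C2 | intermediate
9 | 3-hydroxy-5-[(2R,3R)-3,5,7-trihydroxychroman-2-yl]cyclohexa-3,5-diene-1,2-dione (epigallocatechin ortho-quinone) | Oc1cc(O)c2c(c1)O[C@H](C1=CC(=O)C(=O)C(O)=C1)[C@H](O)C2 | intermediate (not isolated)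
10 | dehydro dimer quinone (dehydrotheasinensin C), the hydroxy-ortho-quinone of 11, drawn anhydrous (present in water as its hydrated hemiketal) | Oc1cc(O)c2c(c1)O[C@H](c1cc(O)c(O)c(O)c1C1=C([C@H]3Oc4cc(O)cc(O)c4C[C@H]3O)C=C(O)C(=O)C1=O)[C@H](O)C2 | intermediate (not isolated)
11 | theasinensin C, the 2'-2' linked (R)-biaryl dimer of (2R,3R)-epigallocatechin | Oc1cc(O)c2c(c1)O[C@H](c1cc(O)c(O)c(O)c1-c1c([C@H]3Oc4cc(O)cc(O)c4C[C@H]3O)cc(O)c(O)c1O)[C@H](O)C2 | target

**Step count and risks**
Total steps: 5. Longest linear sequence: 5.

Step 3 (the proposed new step) is the most likely to fail. The risks are first hydride addition at C2 instead of C4, protonation of 5 at C3 rather than C2 (which still leads to the constitution of 7 but under a different stereochemical model), loss of the benzyl group from 6 to give the ketone, a racemic background reaction, and formation of the trans isomer. The fallback uses established chemistry, sets out from 3 and comes back at 8. Pseudo-base 3 is treated with one equivalent of Hantzsch ester and catalytic achiral diphenyl phosphate, passing through flavylium ion 4, and enol ether 5 is isolated. Its benzyl enol ether is hydrolysed (1 M HCl, THF, rt) to racemic 5,7-bis(benzyloxy)-2-[3,4,5-tris(benzyloxy)phenyl]chroman-3-one F1. The C2–H of F1 is benzylic and flanked by oxygen and carbonyl, so it epimerises readily. A Noyori–Ikariya transfer hydrogenation under dynamic kinetic resolution (RuCl(p-cymene)[TsDPEN], HCO2H/Et3N 5:2, the ligand enantiomer that gives the (3R) alcohol chosen in a test run) then reduces F1 to the cis alcohol (2R,3R)-5,7-bis(benzyloxy)-2-[3,4,5-tris(benzyloxy)phenyl]chroman-3-ol F2. This reaction class is standard for 2-aryl cyclic ketones, though it has not been shown on this ketone. Hydrogenolysis of F2 (H2, Pd(OH)2/C) gives 8.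

Step 2 is the second risk: over-reduction, or decomposition of the acid-labile pseudo-base on handling. The fallback sets out from 2 and comes back at 5. The LiAlH4 reduction mixture is quenched directly into HBF4·OEt2 to precipitate crystalline 3,5,7-tris(benzyloxy)-2-[3,4,5-tris(benzyloxy)phenyl]chromenylium tetrafluoroborate F3 (the classical anthocyanidin protocol). F3 is then reduced at C4 with one equivalent of Hantzsch ester over solid NaHCO3 to give isolated enol ether 5. Step 3 is then run on 5 with 1.2 equivalents of Hantzsch ester, which removes water and achiral acid from the asymmetric step.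

Step 5 is the third risk: over-oxidation, ring-contracted by-products, and formation of the (S)-atropisomer theasinensin E. The fallback sets out from 8 and comes back at 11. The one-pot copper protocol is replaced by an enzymatic aerobic oxidation (laccase or polyphenol oxidase, O2, pH 5.5 citrate buffer, 25 °C) that stops at the dehydro dimer quinone 10. Compound 10 is isolated and purified on Sephadex LH-20, and the purified material is reduced in a separate operation with ascorbic acid or Na2S2O4. Oxidation and reduction can then be optimised independently, and by-products are removed before the axis is released.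

**Further compounds**
F1 | step 3 | (±)-5,7-bis(benzyloxy)-2-[3,4,5-tris(benzyloxy)phenyl]chroman-3-one | O=C1Cc2c(OCc3ccccc3)cc(OCc3ccccc3)cc2OC1c1cc(OCc2ccccc2)c(OCc2ccccc2)c(OCc2ccccc2)c1
F2 | step 3 | (2R,3R)-5,7-bis(benzyloxy)-2-[3,4,5-tris(benzyloxy)phenyl]chroman-3-ol | c1ccccc1COc1cc(OCc2ccccc2)c2c(c1)O[C@H](c1cc(OCc3ccccc3)c(OCc3ccccc3)c(OCc3ccccc3)c1)[C@H](O)C2
F3 | step 2 | 3,5,7-tris(benzyloxy)-2-[3,4,5-tris(benzyloxy)phenyl]chromenylium tetrafluoroborate | [o+]1c(-c2cc(OCc3ccccc3)c(OCc3ccccc3)c(OCc3ccccc3)c2)c(OCc2ccccc2)cc2c(OCc3ccccc3)cc(OCc3ccccc3)cc12.F[B-](F)(F)F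
F0 | step 5 | none | none
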